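## The problem

The target is a bis-decalin meroterpenoid. A left decalin (rings A and B) and a right decalin (rings C and D) are joined by a CH2CH2 bridge that runs from a quaternary carbon of ring B to a quaternary carbon of ring D. Ring A carries a 2,5-bis(sulfooxy)benzyl group on a third quaternary carbon.

There are seven stereocentres. Four are in the left half: the benzylic quaternary carbon, the adjacent CH(CH3), the ring-fusion CH and the bridge-bearing quaternary carbon. Three are in the right half: the bridge-bearing quaternary carbon, the adjacent CH(CH3) and the ring-fusion CH. The two sets are insulated by the bridge and cannot control each other, so each half must be made as one enantiomer and joined stereospecifically.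

Within a half, control is available. The quaternary carbon and its methyl neighbour can be set together, the ring-fusion hydrogen can be set relative to them, and the left bridge carbon can be set from an adjacent C–O stereocentre during the union.

Each trisubstituted alkene lies between a quaternary carbon and a ring-fusion centre and can slip to the tetrasubstituted ring-fusion position under acid. The aryl sulfates hydrolyse with acid or heat and the hydroquinone is air-sensitive, so the arene should travel as its dimethyl ether and the sulfates come last.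

The enabling feature is in ring C. Its alkene runs from the ring-fusion sp2 carbon to a CH, and the ring-fusion CH stereocentre is bonded to the gem-dimethyl carbon. That is the pattern left by a [3,3] shift of an ester enolate onto an allylic carbinol hung on ring D, if one geminal methyl is read as a former carboxyl group.

## Retrosynthesis

**Sulfates and arene.** The O–S bonds are cut first (46 ⇒ hydroquinone 44), then the hydroquinone is masked (44 ⇒ dimethyl ether 42, through quinone 43). Methyl ethers are preferred to silyl or benzyl ethers because they survive dissolving metal, organometallics and hexavalent chromium and come off oxidatively without acid. The precursor 42 is a hydrocarbon skeleton with one robust arene. The forward steps must leave two trisubstituted alkenes alone.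

**The bridge.** In 42 the bond between the bridge CH2 and the quaternary carbon of ring B is cut. This gives primary Grignard reagent 41 (from bromide 24) and allylic picolinate 40, in which the alkene sits between the ring-fusion carbon and the methyl-bearing ring B carbon and the adjacent ring A carbon carries the leaving group. The neighbouring cuts are worse. The central CH2–CH2 bond would need an sp3–sp3 coupling of two β-quaternary partners. The bond to the ring D quaternary carbon would need late alkylation of a hindered enolate with an unactivated iodide and no handle on configuration. The chosen cut splits the molecule into C16 and C22 pieces and makes the quaternary carbon and the final alkene position in one stereospecific event. It asks for γ-attack anti to the picolinate at a fully substituted alkene carbon.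

**Right half, functional groups.** Bromide 24 ⇒ alcohol 23 ⇒ aldehyde 21 ⇒ alcohol 20 ⇒ acid 19. One geminal methyl is traced back to a carboxyl. This costs three forward steps but turns an unfunctionalised quaternary carbon into the α-carbon of an acid, which an ester enolate can deliver. The forward demand is deoxygenation of a hindered, non-enolisable aldehyde.

**Key disconnection.** In 19 the bond between the ring-fusion CH and the carboxyl-bearing quaternary carbon is cut and the alkene CH is reconnected to a carboxyl oxygen. The precursor is δ-lactone 16, a 3-methyl lactone whose carbinol carbon carries the ring D cyclohexenyl group. Other ways to close ring C are less exact. Annulation onto a ring D ketone leaves a carbonyl in ring C and cannot place the geminal pair next to the ring fusion. A cation–olefin closure leaves the alkene position to an elimination that favours the tetrasubstituted ring-fusion isomer. The Claisen transform fixes the alkene by mechanism and ties the ring-fusion configuration to one carbinol centre. The precursor is monocyclic with a single stereocentre to set. The forward reaction must pass through a boat with a quaternary carbon on the central allyl carbon.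

**Lactone to ring D.** 16 ⇒ hydroxy ester 15 ⇒ enone 14 ⇒ carbinol mixture 13 ⇒ enol triflate 8 + aldehyde 12. The bond cut is between the ring D sp2 carbon and the carbinol carbon. An alkenyl–chromium addition is chosen over adding an alkenyllithium to an anhydride or lactone because it tolerates the ester and the hindered triflate. It gives no control at the carbinol, so that centre is reset by oxidation and catalyst-controlled reduction. Aldehyde 12 comes from δ-valerolactone 9 through 10 and 11.

**Ring D.** 8 ⇒ alcohol 7 ⇒ allyl triflate 5 ⇒ ketone 4 ⇒ 2-methylcyclohex-2-en-1-one 1 + allyl bromide 2. The two bonds cut are Cβ–CH3 and Cα–allyl. Alkylating 2,3-dimethylcyclohexanone would face a regiochemistry problem. Conjugate addition generates the enolate (3) at the right carbon, and the electrophile enters anti to the new methyl. The allyl group is a masked 2-hydroxyethyl group. The only demand is enantiofacial control in the methyl addition.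

**Left half, leaving group.** 40 ⇒ allylic alcohol 38 + picolinic acid 39; 38 ⇒ enone 37. The C–O stereocentre is cut back to a ketone because a catalyst-controlled reduction can then set the configuration the anti-SN2′ step needs.

**Ring B.** 37 ⇒ diketone-equivalent 34 ⇒ enone 33. The tetrasubstituted alkene of 37 is the condensation bond of an intramolecular aldol between the ring A ketone α-carbon and a side-chain methyl ketone. A Robinson annulation would put the enone in the wrong ring. The ring-fusion hydrogen is added to the β-carbon of enone 33, where protonation through the all-equatorial chair gives the required isomer.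

**Ring A.** 33 ⇒ tertiary allylic alcohol 32 ⇒ enone 29 + chloro ketal 30 (as Grignard reagent 31); 29 ⇒ ketone 27 ⇒ 1 + 2,5-dimethoxybenzyl bromide 25 (through enolate 26). The side chain is attached by 1,2-addition with oxidative 1,3-transposition. This moves the oxygen to the carbon that will carry the picolinate, which simple enolate chemistry of 27 cannot reach. Ketone 27 is the mirror-image counterpart of 4, with benzyl in place of allyl, so both halves start from the same enone with the two enantiomers of one ligand.

## Roads not taken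

Alternative 1: Ring A would be closed by a Diels–Alder reaction between enantiopure diene A1 and benzylmaleic anhydride A2, cutting the ring-fusion CH–quaternary C bond and the ring CH2–CH bond, to give cis-anhydride A3.
- **Merits.** An endo addition anti to the methyl of A1 would set the benzylic quaternary carbon, its neighbour and the ring-fusion hydrogen in one step. The ring A alkene would arrive in its final position, so no substitution at a fully substituted alkene carbon is needed. In that respect it is better than the chosen plan, which spends eight steps on the left half and relies on a dissolving-metal protonation for the ring-fusion hydrogen.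
- **Weak points.** The regiochemistry requires the more substituted dienophile carbon to bond to the ring carbon of the diene and not to its CH2 terminus; sterics favour the opposite, and two carbonyls give little electronic bias. Both anhydride carbonyls must then be reduced to methyls, one on a quaternary carbon. The whole right decalin, including its quaternary carbon, must still be grown from the alkyne of A3.
- **Comparison.** The chosen plan offsets its longer left half with two pre-formed halves and a bridge made in a single bond.

Alternative 2: Ring D would be closed at its quaternary carbon by a 6-exo Heck cyclisation of enol triflate A4 with Pd(OAc)2 and BINAP, giving vinyl decalin A5.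
- **Merits.** The reaction is catalytic. The geminal methyls are present from the start, which saves the three-step carboxyl-to-methyl detour. β-Hydride elimination can only give the vinyl group, which is a direct precursor of the two-carbon bridge. On step economy within the right half it is at least as good as the chosen plan.
- **Weak points.** The new quaternary centre is set by facial selection in the insertion, under mixed control by the adjacent methyl centre, the ring-fusion centre and the ligand, with a real chance of a mismatched case. A4 itself needs two separately made stereocentres in a 1,4-relationship and a geometrically pure trisubstituted alkene.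
- **Comparison.** The chosen plan sets the quaternary carbon and its neighbour in the opening step by a known tandem reaction and passes chirality to the ring fusion by a stereospecific sigmatropic shift.

Alternative 3: The arene would be built last by a Dötz benzannulation of terminal alkyne A6 with vinylcarbene complex A7, giving hydroquinone monomethyl ether A8.
- **Merits.** The electron-rich arene never meets dissolving metal or hexavalent chromium. A small propargyl electrophile replaces the benzylic bromide in the enolate alkylation. The regiochemistry (alkyl group ortho to the hydroxyl) is reliable for terminal alkynes. On arene survival it is better than the chosen plan.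
- **Weak points.** It changes only the source of the arene; both decalins and the bridge remain to be solved. The terminal alkyne would need masking through the dissolving-metal and Grignard steps. A7 is a labile, unsubstituted vinylcarbene complex used stoichiometrically on the most valuable intermediate. A8 still needs oxidative demethylation, so the endgame is no shorter.
- **Comparison.** In the chosen plan the arene arrives in a commercial bromide at no cost in steps.

Key step: step 12

Assumptions:
- The target is drawn as the free bis(hydrogen sulfate). The last step therefore ends with protonation of the first-formed pyridinium salt on an acid-form resin, although a salt would be the form handled in practice.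
- Metal enolates and alkoxides that are only conjugate bases of numbered compounds are not numbered. Species made in one operation and consumed in the next within a step are numbered as intermediates.
- 2,5-Dimethoxybenzyl bromide, 2-(3-chloropropyl)-2-methyl-1,3-dioxolane and both enantiomers of the Josiphos ligand are taken as catalogue compounds.

Step 1
Reactants: 1 2-methylcyclohex-2-en-1-one; 2 allyl bromide
Product: 4 (2R,3S)-2-allyl-2,3-dimethylcyclohexan-1-one, via magnesium enolate 3 (not isolated)
Conditions: MeMgBr, CuBr·SMe2 (5 mol%), Josiphos ligand 1-[2-(diphenylphosphino)ferrocenyl]ethyldicyclohexylphosphine (6 mol%, enantiomer that gives the 3S centre), t-BuOMe, −78 °C; then 2, DMPU, −78 → 0 °C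
Reagents that add atoms: methylmagnesium bromide, C[Mg]Br
Why: Copper-catalysed asymmetric conjugate addition of the Grignard reagent to the α-substituted enone sets C-3 under ligand control; the regiodefined magnesium enolate 3 is then C-allylated (tandem conjugate addition–enolate alkylation) at its only substituted α-carbon, anti to the new methyl, which makes the quaternary carbon with the two methyls cis.

Step 2
Reactants: 4 (2R,3S)-2-allyl-2,3-dimethylcyclohexan-1-one
Product: 5 (5S,6R)-6-allyl-5,6-dimethylcyclohex-1-en-1-yl trifluoromethanesulfonate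
Conditions: KN(SiMe3)2, THF, −78 °C; PhNTf2, −78 → 0 °C
Reagents that add atoms: N-phenylbis(trifluoromethanesulfonimide), FC(F)(F)S(=O)(=O)N(c1ccccc1)S(=O)(=O)C(F)(F)F
Why: Enolisation is possible only toward C-6 because C-2 is quaternary, so O-sulfonylation of the potassium enolate (enol triflate formation) is regiospecific; no stereocentre is touched.

Step 3
Reactants: 5 allyl enol triflate
Product: 7 (5S,6R)-6-(2-hydroxyethyl)-5,6-dimethylcyclohex-1-en-1-yl trifluoromethanesulfonate, via aldehyde 6 (not isolated)
Conditions: O3, CH2Cl2/MeOH, −78 °C (Sudan red 7B end point); then NaBH4, −78 → 0 °C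
Reagents that add atoms: ozone, [O-][O+]=O
Why: Ozonolysis with reductive work-up: ozone cleaves the monosubstituted alkene far faster than the electron-poor enol triflate, and NaBH4 reduces the ozonide-derived aldehyde 6 in the same flask, so no ketone–aldehyde discrimination is needed.

Step 4
Reactants: 7 hydroxyethyl enol triflate
Product: 8 (5S,6R)-6-[2-(tert-butyldimethylsilyloxy)ethyl]-5,6-dimethylcyclohex-1-en-1-yl trifluoromethanesulfonate
Conditions: TBSCl, imidazole, DMF, 23 °C
Reagents that add atoms: tert-butyldimethylsilyl chloride, CC(C)(C)[Si](C)(C)Cl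
Why: Standard silylation of a primary alcohol; the TBS ether survives the organochromium, hydride, enolate and thermal steps that follow.

Step 5
Reactants: 9 δ-valerolactone
Product: 10 (±)-3-methyltetrahydro-2H-pyran-2-one
Conditions: LiN(iPr)2, THF, −78 °C; MeI, −78 → −20 °C
Reagents that add atoms: iodomethane, CI
Why: Lactone enolate alkylation; the α-methyl centre is left racemic on purpose because it is planarised again in the ketene acetal of step 12.

Step 6
Reactants: 10 3-methyl-δ-valerolactone
Product: 11 methyl (±)-5-hydroxy-2-methylpentanoate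
Conditions: MeOH, H2SO4 (cat.), 65 °C; NaHCO3, then concentrate cold
Reagents that add atoms: methanol, CO
Why: Acid-catalysed transesterification opens the δ-lactone in a large excess of methanol; neutralisation before concentration prevents relactonisation and the hydroxy ester is oxidised without storage.

Step 7
Reactants: 11 methyl 5-hydroxy-2-methylpentanoate
Product: 12 methyl (±)-2-methyl-5-oxopentanoate
Conditions: Dess–Martin periodinane, NaHCO3, CH2Cl2, 23 °C
Reagents that add atoms: none
Why: Dess–Martin oxidation of a primary alcohol to the aldehyde under buffered, non-epimerising conditions (the α-methyl centre is racemic anyway).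

Step 8
Reactants: 8 silyloxyethyl enol triflate; 12 methyl 2-methyl-5-oxopentanoate
Product: 13 methyl (2RS,5RS)-5-{(5S,6R)-6-[2-(tert-butyldimethylsilyloxy)ethyl]-5,6-dimethylcyclohex-1-en-1-yl}-5-hydroxy-2-methylpentanoate
Conditions: CrCl2 (4 equiv), NiCl2 (2 mol%), DMF, 23 °C
Reagents that add atoms: none
Why: Nozaki–Hiyama–Kishi coupling: zerovalent nickel inserts into the hindered enol triflate, transmetalation gives an alkenyl species of trivalent chromium that adds to the aldehyde and ignores the ester; the carbinol forms as a mixture and is corrected in steps 9 and 10.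

Step 9
Reactants: 13 allylic alcohol mixture
Product: 14 methyl (2RS)-5-{(5S,6R)-6-[2-(tert-butyldimethylsilyloxy)ethyl]-5,6-dimethylcyclohex-1-en-1-yl}-2-methyl-5-oxopentanoate
Conditions: Dess–Martin periodinane, NaHCO3, CH2Cl2, 23 °C
Reagents that add atoms: none
Why: Dess–Martin oxidation of the allylic alcohol erases the uncontrolled carbinol centre and gives the ketone needed for reagent-controlled reduction.

Step 10
Reactants: 14 enone ester
Product: 15 methyl (2RS,5R)-5-{(5S,6R)-6-[2-(tert-butyldimethylsilyloxy)ethyl]-5,6-dimethylcyclohex-1-en-1-yl}-5-hydroxy-2-methylpentanoate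
Conditions: (3aS)-1-methyl-3,3-diphenyltetrahydro-1H,3H-pyrrolo[1,2-c][1,3,2]oxazaborole (0.2 equiv), catecholborane, toluene, −78 °C
Reagents that add atoms: none
Why: Corey–Bakshi–Shibata reduction: the oxazaborolidine binds the carbonyl anti to the fully substituted alkenyl group (large) and delivers hydride to give the (5R)-carbinol, the same sense as acetophenone to (R)-1-phenylethanol with this catalyst enantiomer; catecholborane avoids hydroboration of the ring alkene.

Step 11
Reactants: 15 (5R)-hydroxy ester
Product: 16 (3RS,6R)-6-{(5S,6R)-6-[2-(tert-butyldimethylsilyloxy)ethyl]-5,6-dimethylcyclohex-1-en-1-yl}-3-methyltetrahydro-2H-pyran-2-one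
Conditions: pyridinium p-toluenesulfonate (cat.), toluene, 80 °C
Reagents that add atoms: none
Why: Acid-catalysed lactonisation (intramolecular transesterification) at the acyl carbon; the carbinol C–O bond is not broken, so the (R) configuration is retained, and the weak acid does not ionise the allylic alcohol or cleave the TBS ether.

Step 12
Reactants: 16 cyclohexenyl δ-lactone
Product: 19 (1S,5R,6S,8aR)-5-[2-(tert-butyldimethylsilyloxy)ethyl]-1,5,6-trimethyl-1,2,3,5,6,7,8,8a-octahydronaphthalene-1-carboxylic acid, via silyl ketene acetal 17 (not isolated), via silyl ester 18 (not isolated)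
Conditions: LiN(iPr)2, THF, −78 °C; TBSCl, DMPU, −78 → 23 °C; toluene, 110 °C; then K2CO3, MeOH/H2O, 23 °C; citric acid work-up
Reagents that add atoms: none
Why: LiN(iPr)2 removes the lactone α-proton and O-silylation gives cyclic silyl ketene acetal 17, in which the enol ether carbon, the ring oxygen, the carbinol carbon and the ring D alkene make up the 1,5-diene of an Ireland–Claisen rearrangement; on heating, the carbinol C–O bond breaks while the enolate carbon bonds to the alkene CH in a concerted suprafacial [3,3] shift. The closest known reaction type is the ring-contracting Claisen carbocyclisation of alkenyl lactone silyl ketene acetals, which for small lactones runs through a boat because the two-carbon tether bridges the ends of the array. Ring C closes by this ring contraction: the six-membered lactone becomes a six-membered carbocycle made of the two lactone methylenes, the new quaternary carbon, the former carbinol carbon and the two former alkene carbons, so the new alkene must lie between the ring-fusion carbon and the ring CH. The ring-fusion CH stereocentre is controlled by the (R)-carbinol, because the tether holds the breaking C–O bond on the face of ring D that carries the two methyls and the new C–C bond forms on that same face, leaving the hydrogen cis to the silyloxyethyl chain. The quaternary carbon is fixed by the bicyclic boat (carboxyl on the face of the departing oxygen) and later becomes achiral, so both C-3 epimers of 16 converge. The step needs complete 1,3-chirality transfer and no ionisation of the allylic C–O bond, and the forced intramolecular geometry and neutral thermal conditions secure both. K2CO3 in aqueous methanol cleaves silyl ester 18 and leaves the primary alkyl TBS ether intact.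

Step 13
Reactants: 19 decalin carboxylic acid
Product: 20 {(1S,5R,6S,8aR)-5-[2-(tert-butyldimethylsilyloxy)ethyl]-1,5,6-trimethyl-1,2,3,5,6,7,8,8a-octahydronaphthalen-1-yl}methanol
Conditions: LiAlH4, THF, 0 → 66 °C
Reagents that add atoms: none
Why: LiAlH4 reduction of the hindered tertiary carboxylic acid to the neopentyl alcohol; the silyl ether and the isolated trisubstituted alkene are inert.

Step 14
Reactants: 20 neopentyl alcohol
Product: 21 (1S,5R,6S,8aR)-5-[2-(tert-butyldimethylsilyloxy)ethyl]-1,5,6-trimethyl-1,2,3,5,6,7,8,8a-octahydronaphthalene-1-carbaldehyde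
Conditions: Dess–Martin periodinane, NaHCO3, CH2Cl2, 23 °C
Reagents that add atoms: none
Why: Dess–Martin oxidation to a non-enolisable neopentyl aldehyde; no epimerisable centre is adjacent.

Step 15
Reactants: 21 neopentyl aldehyde
Product: 23 2-[(1R,2S,4aS)-1,2,5,5-tetramethyl-1,2,3,4,4a,5,6,7-octahydronaphthalen-1-yl]ethan-1-ol, via hydrazone 22 (not isolated)
Conditions: N2H4·H2O, diethylene glycol, 130 °C; then KOH, 200 °C
Reagents that add atoms: none
Why: Wolff–Kishner reduction (Huang-Minlon procedure): hydrazone 22 loses N2 under hot KOH to turn the formyl group into the second geminal methyl, the classical solution for hindered non-enolisable aldehydes; the same hot KOH/glycol medium cleaves the primary silyl ether, so the free alcohol needed next is obtained, and hydroxide does not isomerise the unconjugated alkene.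

Step 16
Reactants: 23 right-half alcohol
Product: 24 (1R,2S,4aS)-1-(2-bromoethyl)-1,2,5,5-tetramethyl-1,2,3,4,4a,5,6,7-octahydronaphthalene
Conditions: CBr4, PPh3, CH2Cl2, 0 °C
Reagents that add atoms: tetrabromomethane, BrC(Br)(Br)Br
Why: Appel bromination of a primary alcohol whose carbinol carbon is two bonds from the quaternary centre, so substitution is unhindered.

Step 17
Reactants: 1 2-methylcyclohex-2-en-1-one; 25 2,5-dimethoxybenzyl bromide
Product: 27 (2S,3R)-2-(2,5-dimethoxybenzyl)-2,3-dimethylcyclohexan-1-one, via magnesium enolate 26 (not isolated)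
Conditions: MeMgBr, CuBr·SMe2 (5 mol%), mirror-image Josiphos ligand of step 1 (6 mol%, gives the 3R centre), t-BuOMe, −78 °C; then 25, DMPU, −78 → 0 °C
Reagents that add atoms: methylmagnesium bromide, C[Mg]Br
Why: The same tandem asymmetric conjugate addition–enolate alkylation as step 1 with the mirror-image ligand; the reactive benzylic bromide enters anti to the new methyl, giving the quaternary carbon with the two methyls cis.

Step 18
Reactants: 27 benzyl dimethylcyclohexanone
Product: 29 (5R,6S)-6-(2,5-dimethoxybenzyl)-5,6-dimethylcyclohex-2-en-1-one, via silyl enol ether 28 (not isolated)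
Conditions: LiN(iPr)2, THF, −78 °C; TMSCl; then Pd(OAc)2 (1.1 equiv), MeCN, 23 °C
Reagents that add atoms: none
Why: Saegusa–Ito dehydrogenation: the kinetic enolate can form only toward C-6, its TMS enol ether 28 is palladated by Pd(OAc)2 and β-hydride elimination gives the enone.

Step 19
Reactants: 29 6,6-disubstituted cyclohexenone; 30 2-(3-chloropropyl)-2-methyl-1,3-dioxolane
Product: 32 (1RS,5R,6S)-6-(2,5-dimethoxybenzyl)-5,6-dimethyl-1-[3-(2-methyl-1,3-dioxolan-2-yl)propyl]cyclohex-2-en-1-ol, via Grignard reagent 31 (not isolated)
Conditions: 30, Mg, THF, 50 °C; then CeCl3, THF, −78 °C; 29, −78 → 0 °C; NH4Cl work-up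
Reagents that add atoms: none
Why: 1,2-Addition of a Grignard reagent to a hindered enone, with CeCl3 suppressing enolisation and conjugate addition; the configuration of the new carbinol is irrelevant because it is lost in step 20.

Step 20
Reactants: 32 tertiary allylic alcohol
Product: 33 (4S,5R)-4-(2,5-dimethoxybenzyl)-4,5-dimethyl-3-[3-(2-methyl-1,3-dioxolan-2-yl)propyl]cyclohex-2-en-1-one
Conditions: pyridinium chlorochromate [C5H5NH][CrO3Cl], Celite, CH2Cl2, 23 °C
Reagents that add atoms: pyridinium chlorochromate, [O-][Cr](=O)(=O)Cl.c1cc[nH+]cc1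
Why: Babler–Dauben oxidative transposition: the chromate ester of the tertiary allylic alcohol undergoes a [3,3] shift and the secondary chromate is oxidised, moving the oxygen to C-3 of the old ring and leaving the side chain on the β-carbon of the new enone.

Step 21
Reactants: 33 transposed enone
Product: 34 (3S,4S,5R)-4-(2,5-dimethoxybenzyl)-4,5-dimethyl-3-[3-(2-methyl-1,3-dioxolan-2-yl)propyl]cyclohexan-1-one
Conditions: Li, NH3/THF, t-BuOH (1 equiv), −78 °C; then NH4Cl
Reagents that add atoms: none
Why: Dissolving-metal (Birch-type) reduction of the enone: the β-carbanion is protonated axially through the chair in which the side chain, the benzyl group and the C-5 methyl are all equatorial, which puts the new hydrogen cis to the benzyl group (3S); with one equivalent of proton donor at −78 °C the ketal and the dimethoxyarene are not reduced.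

Step 22
Reactants: 34 saturated keto ketal
Product: 37 (3R,4S,4aR)-4-(2,5-dimethoxybenzyl)-3,4,8-trimethyl-3,4,4a,5,6,7-hexahydronaphthalen-1(2H)-one, via diketone 35 (not isolated), via ketol 36 (not isolated)
Conditions: 2 M HCl, THF, 23 °C; then KOH, MeOH, 65 °C
Reagents that add atoms: none
Why: Ketal hydrolysis followed by intramolecular aldol condensation: only the C-2 enolate attacking the side-chain ketone gives a ketol (36) that can dehydrate, because the alternative closure gives a bridged bicyclo[3.3.1] ketol with a bridgehead hydroxyl that can only revert; E1cB dehydration gives the conjugated tetrasubstituted enone, and the ring-fusion centre is not enolisable.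

Step 23
Reactants: 37 bicyclic enone
Product: 38 (1R,3R,4S,4aR)-4-(2,5-dimethoxybenzyl)-3,4,8-trimethyl-1,2,3,4,4a,5,6,7-octahydronaphthalen-1-ol
Conditions: (3aS)-1-methyl-3,3-diphenyltetrahydro-1H,3H-pyrrolo[1,2-c][1,3,2]oxazaborole (0.3 equiv), catecholborane, toluene, −78 → −40 °C
Reagents that add atoms: none
Why: Corey–Bakshi–Shibata reduction: with the fully substituted alkenyl carbon as the large group this catalyst enantiomer delivers hydride to the face of the two methyls and gives the (1R)-alcohol, whose pseudoaxial hydroxyl also avoids allylic strain with the C-8 methyl.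

Step 24
Reactants: 38 (1R)-allylic alcohol; 39 picolinic acid
Product: 40 (1R,3R,4S,4aR)-4-(2,5-dimethoxybenzyl)-3,4,8-trimethyl-1,2,3,4,4a,5,6,7-octahydronaphthalen-1-yl pyridine-2-carboxylate
Conditions: N,N'-dicyclohexylcarbodiimide, 4-(dimethylamino)pyridine (cat.), CH2Cl2, 23 °C
Reagents that add atoms: none
Why: Steglich esterification of the secondary allylic alcohol with picolinic acid; no bond to the stereocentre is broken.

Step 25
Reactants: 24 right-half bromide; 40 left-half picolinate
Product: 42 2-{[(1S,2R,5S,8aR)-1,2,5-trimethyl-5-{2-[(1R,2S,4aS)-1,2,5,5-tetramethyl-1,2,3,4,4a,5,6,7-octahydronaphthalen-1-yl]ethyl}-1,2,3,5,6,7,8,8a-octahydronaphthalen-1-yl]methyl}-1,4-dimethoxybenzene, via Grignard reagent 41 (not isolated)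
Conditions: 24, Mg, THF, 45 °C; CuBr·SMe2 (0.5 equiv per Grignard), THF, −40 °C; then 40 (0.5 equiv), −40 → 0 °C
Reagents that add atoms: none
Why: Copper-mediated anti-SN2′ allylic substitution of a picolinate by a Grignard reagent: chelation of magnesium by the picolinate activates the leaving group and directs the organocopper to the γ-carbon on the face opposite to the pseudoaxial C–O bond, so the bridge carbon enters on the face of the two ring A methyls, creating the (S) quaternary carbon and moving the alkene into ring A.

Step 26
Reactants: 42 bis-decalin dimethyl ether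
Product: 44 2-{[(1S,2R,5S,8aR)-1,2,5-trimethyl-5-{2-[(1R,2S,4aS)-1,2,5,5-tetramethyl-1,2,3,4,4a,5,6,7-octahydronaphthalen-1-yl]ethyl}-1,2,3,5,6,7,8,8a-octahydronaphthalen-1-yl]methyl}benzene-1,4-diol, via quinone 43 (not isolated)
Conditions: (NH4)2Ce(NO3)6, MeCN/H2O, 0 °C; then Na2S2O4, H2O/EtOAc, 23 °C
Reagents that add atoms: water, O
Why: Oxidative demethylation of the hydroquinone dimethyl ether by tetravalent cerium gives quinone 43 (quinone oxygens from water), which Na2S2O4 reduces to the hydroquinone in the same work-up; the isolated trisubstituted alkenes should not be oxidised under these conditions.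

Step 27
Reactants: 44 bis-decalin hydroquinone
Product: 46 2-{[(1S,2R,5S,8aR)-1,2,5-trimethyl-5-{2-[(1R,2S,4aS)-1,2,5,5-tetramethyl-1,2,3,4,4a,5,6,7-octahydronaphthalen-1-yl]ethyl}-1,2,3,5,6,7,8,8a-octahydronaphthalen-1-yl]methyl}-1,4-phenylene bis(hydrogen sulfate), via pyridinium sulfate salt 45 (not isolated)
Conditions: SO3·pyridine, pyridine, 50 °C; then H+-form cation-exchange resin, MeOH/H2O, 0 °C
Reagents that add atoms: sulfur trioxide–pyridine complex, O=S(=O)=O.c1ccncc1
Why: O-Sulfation of both phenols by the SO3·pyridine complex gives bis(pyridinium sulfate) 45; brief cold cation exchange gives the free bis(hydrogen sulfate) as drawn, with acid contact too short to move the alkenes.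

## Compound list

1 | 2-methylcyclohex-2-en-1-one | CC1=CCCCC1=O | starting material
2 | allyl bromide | C=CCBr | starting material
3 | bromomagnesium (3S)-2,3-dimethylcyclohex-1-en-1-olate | C[C@H]1CCCC(O[Mg]Br)=C1C | intermediate
4 | (2R,3S)-2-allyl-2,3-dimethylcyclohexan-1-one | O=C1CCC[C@H](C)[C@@]1(C)CC=C | intermediate
5 | (5S,6R)-6-allyl-5,6-dimethylcyclohex-1-en-1-yl trifluoromethanesulfonate | FC(F)(F)S(=O)(=O)OC1=CCC[C@H](C)[C@@]1(C)CC=C | intermediate
6 | (5S,6R)-5,6-dimethyl-6-(2-oxoethyl)cyclohex-1-en-1-yl trifluoromethanesulfonate | FC(F)(F)S(=O)(=O)OC1=CCC[C@H](C)[C@@]1(C)CC=O | intermediate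
7 | (5S,6R)-6-(2-hydroxyethyl)-5,6-dimethylcyclohex-1-en-1-yl trifluoromethanesulfonate | FC(F)(F)S(=O)(=O)OC1=CCC[C@H](C)[C@@]1(C)CCO | intermediate
8 | (5S,6R)-6-[2-(tert-butyldimethylsilyloxy)ethyl]-5,6-dimethylcyclohex-1-en-1-yl trifluoromethanesulfonate | FC(F)(F)S(=O)(=O)OC1=CCC[C@H](C)[C@@]1(C)CCO[Si](C)(C)C(C)(C)C | intermediate
9 | δ-valerolactone (tetrahydro-2H-pyran-2-one) | O=C1CCCCO1 | starting material
10 | (±)-3-methyltetrahydro-2H-pyran-2-one | CC1CCCOC1=O | intermediate
11 | methyl (±)-5-hydroxy-2-methylpentanoate | COC(=O)C(C)CCCO | intermediate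
12 | methyl (±)-2-methyl-5-oxopentanoate | COC(=O)C(C)CCC=O | intermediate
13 | methyl (2RS,5RS)-5-{(5S,6R)-6-[2-(tert-butyldimethylsilyloxy)ethyl]-5,6-dimethylcyclohex-1-en-1-yl}-5-hydroxy-2-methylpentanoate | COC(=O)C(C)CCC(O)C1=CCC[C@H](C)[C@@]1(C)CCO[Si](C)(C)C(C)(C)C | intermediate
14 | methyl (2RS)-5-{(5S,6R)-6-[2-(tert-butyldimethylsilyloxy)ethyl]-5,6-dimethylcyclohex-1-en-1-yl}-2-methyl-5-oxopentanoate | COC(=O)C(C)CCC(=O)C1=CCC[C@H](C)[C@@]1(C)CCO[Si](C)(C)C(C)(C)C | intermediate
15 | methyl (2RS,5R)-5-{(5S,6R)-6-[2-(tert-butyldimethylsilyloxy)ethyl]-5,6-dimethylcyclohex-1-en-1-yl}-5-hydroxy-2-methylpentanoate | COC(=O)C(C)CC[C@@H](O)C1=CCC[C@H](C)[C@@]1(C)CCO[Si](C)(C)C(C)(C)C | intermediate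
16 | (3RS,6R)-6-{(5S,6R)-6-[2-(tert-butyldimethylsilyloxy)ethyl]-5,6-dimethylcyclohex-1-en-1-yl}-3-methyltetrahydro-2H-pyran-2-one | CC1CC[C@@H](OC1=O)C1=CCC[C@H](C)[C@@]1(C)CCO[Si](C)(C)C(C)(C)C | intermediate
17 | (2R)-6-(tert-butyldimethylsilyloxy)-2-{(5S,6R)-6-[2-(tert-butyldimethylsilyloxy)ethyl]-5,6-dimethylcyclohex-1-en-1-yl}-5-methyl-3,4-dihydro-2H-pyran | CC1=C(O[Si](C)(C)C(C)(C)C)O[C@H](CC1)C1=CCC[C@H](C)[C@@]1(C)CCO[Si](C)(C)C(C)(C)C | intermediate
18 | tert-butyldimethylsilyl (1S,5R,6S,8aR)-5-[2-(tert-butyldimethylsilyloxy)ethyl]-1,5,6-trimethyl-1,2,3,5,6,7,8,8a-octahydronaphthalene-1-carboxylate | CC(C)(C)[Si](C)(C)OCC[C@@]1(C)C2=CCC[C@](C)(C(=O)O[Si](C)(C)C(C)(C)C)[C@@H]2CC[C@@H]1C | intermediate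
19 | (1S,5R,6S,8aR)-5-[2-(tert-butyldimethylsilyloxy)ethyl]-1,5,6-trimethyl-1,2,3,5,6,7,8,8a-octahydronaphthalene-1-carboxylic acid | CC(C)(C)[Si](C)(C)OCC[C@@]1(C)C2=CCC[C@](C)(C(=O)O)[C@@H]2CC[C@@H]1C | intermediate
20 | {(1S,5R,6S,8aR)-5-[2-(tert-butyldimethylsilyloxy)ethyl]-1,5,6-trimethyl-1,2,3,5,6,7,8,8a-octahydronaphthalen-1-yl}methanol | CC(C)(C)[Si](C)(C)OCC[C@@]1(C)C2=CCC[C@](C)(CO)[C@@H]2CC[C@@H]1C | intermediate
21 | (1S,5R,6S,8aR)-5-[2-(tert-butyldimethylsilyloxy)ethyl]-1,5,6-trimethyl-1,2,3,5,6,7,8,8a-octahydronaphthalene-1-carbaldehyde | CC(C)(C)[Si](C)(C)OCC[C@@]1(C)C2=CCC[C@](C)(C=O)[C@@H]2CC[C@@H]1C | intermediate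
22 | hydrazone of aldehyde 21 (1S,5R,6S,8aR) | CC(C)(C)[Si](C)(C)OCC[C@@]1(C)C2=CCC[C@](C)(C=NN)[C@@H]2CC[C@@H]1C | intermediate
23 | 2-[(1R,2S,4aS)-1,2,5,5-tetramethyl-1,2,3,4,4a,5,6,7-octahydronaphthalen-1-yl]ethan-1-ol | OCC[C@@]1(C)C2=CCCC(C)(C)[C@@H]2CC[C@@H]1C | intermediate
24 | (1R,2S,4aS)-1-(2-bromoethyl)-1,2,5,5-tetramethyl-1,2,3,4,4a,5,6,7-octahydronaphthalene | BrCC[C@@]1(C)C2=CCCC(C)(C)[C@@H]2CC[C@@H]1C | intermediate
25 | 2,5-dimethoxybenzyl bromide [2-(bromomethyl)-1,4-dimethoxybenzene] | COc1ccc(OC)c(CBr)c1 | starting material
26 | bromomagnesium (3R)-2,3-dimethylcyclohex-1-en-1-olate | C[C@@H]1CCCC(O[Mg]Br)=C1C | intermediate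
27 | (2S,3R)-2-(2,5-dimethoxybenzyl)-2,3-dimethylcyclohexan-1-one | C[C@@H]1CCCC(=O)[C@@]1(C)Cc1cc(OC)ccc1OC | intermediate
28 | {[(5R,6S)-6-(2,5-dimethoxybenzyl)-5,6-dimethylcyclohex-1-en-1-yl]oxy}trimethylsilane | C[C@@H]1CCC=C(O[Si](C)(C)C)[C@@]1(C)Cc1cc(OC)ccc1OC | intermediate
29 | (5R,6S)-6-(2,5-dimethoxybenzyl)-5,6-dimethylcyclohex-2-en-1-one | C[C@@H]1CC=CC(=O)[C@@]1(C)Cc1cc(OC)ccc1OC | intermediate
30 | 2-(3-chloropropyl)-2-methyl-1,3-dioxolane | ClCCCC1(C)OCCO1 | starting material
31 | [3-(2-methyl-1,3-dioxolan-2-yl)propyl]magnesium chloride | Cl[Mg]CCCC1(C)OCCO1 | intermediate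
32 | (1RS,5R,6S)-6-(2,5-dimethoxybenzyl)-5,6-dimethyl-1-[3-(2-methyl-1,3-dioxolan-2-yl)propyl]cyclohex-2-en-1-ol | C[C@@H]1CC=CC(O)(CCCC2(C)OCCO2)[C@@]1(C)Cc1cc(OC)ccc1OC | intermediate
33 | (4S,5R)-4-(2,5-dimethoxybenzyl)-4,5-dimethyl-3-[3-(2-methyl-1,3-dioxolan-2-yl)propyl]cyclohex-2-en-1-one | C[C@@H]1CC(=O)C=C(CCCC2(C)OCCO2)[C@@]1(C)Cc1cc(OC)ccc1OC | intermediate
34 | (3S,4S,5R)-4-(2,5-dimethoxybenzyl)-4,5-dimethyl-3-[3-(2-methyl-1,3-dioxolan-2-yl)propyl]cyclohexan-1-one | C[C@@H]1CC(=O)C[C@H](CCCC2(C)OCCO2)[C@@]1(C)Cc1cc(OC)ccc1OC | intermediate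
35 | (3S,4S,5R)-4-(2,5-dimethoxybenzyl)-4,5-dimethyl-3-(4-oxopentyl)cyclohexan-1-one | C[C@@H]1CC(=O)C[C@H](CCCC(C)=O)[C@@]1(C)Cc1cc(OC)ccc1OC | intermediate
36 | (3R,4S,4aS,8RS,8aRS)-4-(2,5-dimethoxybenzyl)-8-hydroxy-3,4,8-trimethyloctahydronaphthalen-1(2H)-one | C[C@@H]1CC(=O)C2C(C)(O)CCC[C@@H]2[C@@]1(C)Cc1cc(OC)ccc1OC | intermediate
37 | (3R,4S,4aR)-4-(2,5-dimethoxybenzyl)-3,4,8-trimethyl-3,4,4a,5,6,7-hexahydronaphthalen-1(2H)-one | C[C@@H]1CC(=O)C2=C(C)CCC[C@@H]2[C@@]1(C)Cc1cc(OC)ccc1OC | intermediate
38 | (1R,3R,4S,4aR)-4-(2,5-dimethoxybenzyl)-3,4,8-trimethyl-1,2,3,4,4a,5,6,7-octahydronaphthalen-1-ol | C[C@@H]1C[C@@H](O)C2=C(C)CCC[C@@H]2[C@@]1(C)Cc1cc(OC)ccc1OC | intermediate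
39 | picolinic acid (pyridine-2-carboxylic acid) | OC(=O)c1ccccn1 | starting material
40 | (1R,3R,4S,4aR)-4-(2,5-dimethoxybenzyl)-3,4,8-trimethyl-1,2,3,4,4a,5,6,7-octahydronaphthalen-1-yl pyridine-2-carboxylate | C[C@@H]1C[C@@H](OC(=O)c2ccccn2)C2=C(C)CCC[C@@H]2[C@@]1(C)Cc1cc(OC)ccc1OC | intermediate
41 | {2-[(1R,2S,4aS)-1,2,5,5-tetramethyl-1,2,3,4,4a,5,6,7-octahydronaphthalen-1-yl]ethyl}magnesium bromide | Br[Mg]CC[C@@]1(C)C2=CCCC(C)(C)[C@@H]2CC[C@@H]1C | intermediate
42 | 2-{[(1S,2R,5S,8aR)-1,2,5-trimethyl-5-{2-[(1R,2S,4aS)-1,2,5,5-tetramethyl-1,2,3,4,4a,5,6,7-octahydronaphthalen-1-yl]ethyl}-1,2,3,5,6,7,8,8a-octahydronaphthalen-1-yl]methyl}-1,4-dimethoxybenzene | C[C@@H]1CC=C2[C@H](CCC[C@@]2(C)CC[C@@]2(C)C3=CCCC(C)(C)[C@@H]3CC[C@@H]2C)[C@@]1(C)Cc1cc(OC)ccc1OC | intermediate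
43 | 2-{[left–right bis-decalin of 42]methyl}cyclohexa-2,5-diene-1,4-dione (configuration as 42) | C[C@@H]1CC=C2[C@H](CCC[C@@]2(C)CC[C@@]2(C)C3=CCCC(C)(C)[C@@H]3CC[C@@H]2C)[C@@]1(C)CC1=CC(=O)C=CC1=O | intermediate
44 | 2-{[(1S,2R,5S,8aR)-1,2,5-trimethyl-5-{2-[(1R,2S,4aS)-1,2,5,5-tetramethyl-1,2,3,4,4a,5,6,7-octahydronaphthalen-1-yl]ethyl}-1,2,3,5,6,7,8,8a-octahydronaphthalen-1-yl]methyl}benzene-1,4-diol | C[C@@H]1CC=C2[C@H](CCC[C@@]2(C)CC[C@@]2(C)C3=CCCC(C)(C)[C@@H]3CC[C@@H]2C)[C@@]1(C)Cc1cc(O)ccc1O | intermediate
45 | bis(pyridinium) salt of the bis-sulfate 46 | C[C@@H]1CC=C2[C@H](CCC[C@@]2(C)CC[C@@]2(C)C3=CCCC(C)(C)[C@@H]3CC[C@@H]2C)[C@@]1(C)Cc1cc(OS(=O)(=O)[O-])ccc1OS(=O)(=O)[O-].c1cc[nH+]cc1.c1cc[nH+]cc1 | intermediate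
46 | 2-{[(1S,2R,5S,8aR)-1,2,5-trimethyl-5-{2-[(1R,2S,4aS)-1,2,5,5-tetramethyl-1,2,3,4,4a,5,6,7-octahydronaphthalen-1-yl]ethyl}-1,2,3,5,6,7,8,8a-octahydronaphthalen-1-yl]methyl}-1,4-phenylene bis(hydrogen sulfate) | C[C@@H]1CC=C2[C@H](CCC[C@@]2(C)CC[C@@]2(C)C3=CCCC(C)(C)[C@@H]3CC[C@@H]2C)[C@@]1(C)Cc1cc(OS(=O)(=O)O)ccc1OS(=O)(=O)O | target

## Step count and risk

Total: 27 steps. Longest linear sequence: 16 steps from 2-methylcyclohex-2-en-1-one (steps 1–4, 8–16, 25–27). The left half (steps 17–24, 8 steps) and the aldehyde (steps 5–7, 3 steps) run in parallel.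

**Step 12 (key step).** The most likely failure is that the bicyclic boat is not reached. The quaternary carbon on the central allyl carbon is pressed against the silyloxy-bearing ketene acetal carbon, so ionisation of the allylic C–O bond, elimination or simple desilylation back to the lactone may outrun the sigmatropic shift.

Fallback, from 8, rejoining at 19: the forcing tether is cut open, the same bond is made through an unconstrained chair, and ring C is closed afterwards.
- CrCl2/NiCl2 coupling of triflate 8 with acetaldehyde would give the carbinol mixture 1-(cyclohexenyl)ethanol F1.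
- Dess–Martin oxidation gives methyl ketone F2, and oxazaborolidine/catecholborane reduction as in step 10 gives the (R)-carbinol F3.
- Esterification with 2-methylhex-5-enoic acid (N,N'-dicyclohexylcarbodiimide, 4-(dimethylamino)pyridine) gives allylic ester F4.
- Ireland–Claisen rearrangement (LiN(iPr)2, TMSCl, THF, −78 → 65 °C) delivers the enolate carbon to the ring D alkene CH on the face of the departing oxygen. With the carbinol methyl turned away from the quaternary carbon, that is the same face as in step 12. The product is diene acid F5.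
- Ring-closing metathesis with second-generation Grubbs catalyst expels propene and closes ring C. It gives acid 19, which is separated from the epimeric acid F6 (epimer at the carboxyl-bearing carbon).

**Step 23.** The likely failure is poor facial selectivity. The substrate's preference for axial hydride entry, which would give the equatorial alcohol, may override the catalyst at this hindered, cross-conjugated ketone.

Fallback, from 37, rejoining at 40: NaBH4/CeCl3 reduction under substrate control. If it delivers the equatorial (1S)-alcohol F7, Mitsunobu esterification with picolinic acid 39 (PPh3, diisopropyl azodicarboxylate) inverts C-1 and gives picolinate 40 directly.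

**Step 25.** The likely failure is slow substitution at the fully substituted γ-carbon. The required anti trajectory is not the chair-axial one for ring B. Direct substitution at the carbinol carbon, reduction or elimination of the activated picolinate may then compete. The step also consumes an excess of the valuable Grignard reagent.

Fallback, from 37 and 41, rejoining at 42: the halves are joined as an ester and the quaternary carbon is made intramolecularly.
- Carboxylation of Grignard reagent 41 with CO2 gives the right-half propanoic acid F8.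
- The (1S)-alcohol F7, from Luche reduction of 37, is esterified with F8 to allylic ester F9.
- Ireland–Claisen rearrangement (LiN(iPr)2, TMSCl, THF, −78 → 65 °C) transfers the ester α-carbon suprafacially to the face of the two ring A methyls. This creates the quaternary carbon with the ring A alkene in place and gives bridge carboxylic acid F10.
- Barton reductive decarboxylation (N-hydroxypyridine-2-thione ester, t-BuSH at high concentration, light) removes the carboxyl group and gives 42. The high thiol concentration is needed to outpace a 1,2-vinyl shift of the homoallylic radical.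

**Step 21.** The likely failures are protonation of the β-carbon from the wrong face if the all-equatorial chair is not the reacting conformer, and over-reduction of the ketone or partial reduction of the arene.

Fallback, from 33, rejoining at 37: aqueous HCl/THF removes the ketal to give enedione F11. [(Ph3P)CuH]6 in toluene then delivers hydride to the β-carbon, and the copper enolate closes ring B on the side-chain ketone in the same operation. This gives ketol 36, which KOH/MeOH dehydrates to 37.

## Further compounds

F1 | step 12 | (1RS)-1-{(5S,6R)-6-[2-(tert-butyldimethylsilyloxy)ethyl]-5,6-dimethylcyclohex-1-en-1-yl}ethan-1-ol | CC(O)C1=CCC[C@H](C)[C@@]1(C)CCO[Si](C)(C)C(C)(C)C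
F2 | step 12 | 1-{(5S,6R)-6-[2-(tert-butyldimethylsilyloxy)ethyl]-5,6-dimethylcyclohex-1-en-1-yl}ethan-1-one | CC(=O)C1=CCC[C@H](C)[C@@]1(C)CCO[Si](C)(C)C(C)(C)C
F3 | step 12 | (1R)-1-{(5S,6R)-6-[2-(tert-butyldimethylsilyloxy)ethyl]-5,6-dimethylcyclohex-1-en-1-yl}ethan-1-ol | C[C@@H](O)C1=CCC[C@H](C)[C@@]1(C)CCO[Si](C)(C)C(C)(C)C
F4 | step 12 | (1R)-1-{(5S,6R)-6-[2-(tert-butyldimethylsilyloxy)ethyl]-5,6-dimethylcyclohex-1-en-1-yl}ethyl (2RS)-2-methylhex-5-enoate | C=CCCC(C)C(=O)O[C@H](C)C1=CCC[C@H](C)[C@@]1(C)CCO[Si](C)(C)C(C)(C)C
F5 | step 12 | 2-[(1R,3R,4S)-3-{2-[(tert-butyldimethylsilyl)oxy]ethyl}-2-ethylidene-3,4-dimethylcyclohexyl]-2-methylhex-5-enoic acid (both epimers at C-2 of the acid) | CC=C1[C@@H](CC[C@H](C)[C@@]1(C)CCO[Si](C)(C)C(C)(C)C)C(C)(CCC=C)C(=O)O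
F6 | step 12 | (1R,5R,6S,8aR)-5-[2-(tert-butyldimethylsilyloxy)ethyl]-1,5,6-trimethyl-1,2,3,5,6,7,8,8a-octahydronaphthalene-1-carboxylic acid | CC(C)(C)[Si](C)(C)OCC[C@@]1(C)C2=CCC[C@@](C)(C(=O)O)[C@@H]2CC[C@@H]1C
F7 | step 23 | (1S,3R,4S,4aR)-4-(2,5-dimethoxybenzyl)-3,4,8-trimethyl-1,2,3,4,4a,5,6,7-octahydronaphthalen-1-ol | C[C@@H]1C[C@H](O)C2=C(C)CCC[C@@H]2[C@@]1(C)Cc1cc(OC)ccc1OC
F8 | step 25 | 3-[(1R,2S,4aS)-1,2,5,5-tetramethyl-1,2,3,4,4a,5,6,7-octahydronaphthalen-1-yl]propanoic acid | OC(=O)CC[C@@]1(C)C2=CCCC(C)(C)[C@@H]2CC[C@@H]1C
F9 | step 25 | (1S,3R,4S,4aR)-4-(2,5-dimethoxybenzyl)-3,4,8-trimethyl-1,2,3,4,4a,5,6,7-octahydronaphthalen-1-yl 3-[(1R,2S,4aS)-1,2,5,5-tetramethyl-1,2,3,4,4a,5,6,7-octahydronaphthalen-1-yl]propanoate | C[C@@H]1C[C@H](OC(=O)CC[C@@]2(C)C3=CCCC(C)(C)[C@@H]3CC[C@@H]2C)C2=C(C)CCC[C@@H]2[C@@]1(C)Cc1cc(OC)ccc1OC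
F10 | step 25 | (2RS)-2-[(1S,4aR,5S,6R)-5-(2,5-dimethoxybenzyl)-1,5,6-trimethyl-1,2,3,4,4a,5,6,7-octahydronaphthalen-1-yl]-3-[(1R,2S,4aS)-1,2,5,5-tetramethyl-1,2,3,4,4a,5,6,7-octahydronaphthalen-1-yl]propanoic acid | C[C@@H]1CC=C2[C@H](CCC[C@@]2(C)C(C(=O)O)C[C@@]2(C)C3=CCCC(C)(C)[C@@H]3CC[C@@H]2C)[C@@]1(C)Cc1cc(OC)ccc1OC
F11 | step 21 | (4S,5R)-4-(2,5-dimethoxybenzyl)-4,5-dimethyl-3-(4-oxopentyl)cyclohex-2-en-1-one | C[C@@H]1CC(=O)C=C(CCCC(C)=O)[C@@]1(C)Cc1cc(OC)ccc1OC
A1 | alternative 1 | 1-ethynyl-1-methyl-2-vinylcyclohex-2-ene (single enantiomer) | C=CC1=CCCC[C@@]1(C)C#C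
A2 | alternative 1 | 3-(2,5-dimethoxybenzyl)furan-2,5-dione | O=C1OC(=O)C(Cc2cc(OC)ccc2OC)=C1
A3 | alternative 1 | left decalin as cis-fused anhydride carrying the 2,5-dimethoxybenzyl and ethynyl groups | O=C1OC(=O)[C@@]2(Cc3cc(OC)ccc3OC)[C@H]3CCC[C@@](C)(C#C)C3=CC[C@@H]12
A4 | alternative 2 | 6-[(4E)-3,4-dimethylhex-4-en-1-yl]-5,5-dimethylcyclohex-1-en-1-yl trifluoromethanesulfonate (configuration as in the SMILES) | C/C=C(\C)[C@@H](C)CC[C@@H]1C(OS(=O)(=O)C(F)(F)F)=CCCC1(C)C
A5 | alternative 2 | 1,2,5,5-tetramethyl-1-vinyl-1,2,3,4,4a,5,6,7-octahydronaphthalene (right decalin with vinyl on the quaternary carbon) | C=C[C@@]1(C)C2=CCCC(C)(C)[C@@H]2CC[C@@H]1C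
A6 | alternative 3 | bis-decalin of 42 with prop-2-ynyl in place of the benzyl group | C[C@@H]1CC=C2[C@H](CCC[C@@]2(C)CC[C@@]2(C)C3=CCCC(C)(C)[C@@H]3CC[C@@H]2C)[C@@]1(C)CC#C
A7 | alternative 3 | pentacarbonyl(1-methoxyprop-2-en-1-ylidene)chromium, (CO)5Cr=C(OMe)CH=CH2 | COC(C=C)=[Cr](=C=O)(=C=O)(=C=O)(=C=O)=C=O
A8 | alternative 3 | hydroquinone monomethyl ether with the complete skeleton | C[C@@H]1CC=C2[C@H](CCC[C@@]2(C)CC[C@@]2(C)C3=CCCC(C)(C)[C@@H]3CC[C@@H]2C)[C@@]1(C)Cc1cc(OC)ccc1O
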